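**Retrosynthetic overview**

1. Target 21 comes from fluoride desilylation of the 4-silyloxy-2H-chromene 20. Ring C is the only ring made; rings A and B are bought.
2. 20 comes from ring-closing metathesis of 19. The strategy rests on C3 of ring C being an unsubstituted CH2 between the C4 carbonyl and C2, so the C3–C4 bond can be made as the C=C of a cyclic silyl enol ether from a vinyl group on C2 and a C4 enol ether on C4a.
3. 19 comes from ketone 18, which comes from phenol 9 and cinnamyl carbonate 17 by iridium-catalysed branched allylic etherification (O1–C2 bond and the C2 stereocentre).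
4. 9 comes from phloroacetophenone 1. After bis-silylation the one free OH (future O1) steers methyl to its ortho carbon (iodination, Negishi) and prenyl to its para carbon (Mitsunobu, para-Claisen). This fixes the 8-methyl-6-prenyl pattern without having to distinguish two near-identical ortho hydroxyls.
5. 17 comes from 2,4-dibromoanisole 10 by selective Br–Li exchange and prenylation, Heck reaction, DIBAL reduction and carbonate formation.

Key step: step 12

Remark on the chemistry: the (Sa,Sc,Sc) enantiomer of the phosphoramidite ligand is assumed to give the S ether in step 10, by analogy with the sense usual for heteroatom nucleophiles on cinnamyl carbonates; if the sense proved opposite, the antipodal ligand would be used.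

**Route**

Step 1
Reactants: 1 2,4,6-trihydroxyacetophenone (dried)
Product: 2 1-[2-hydroxy-4,6-bis(tert-butyldimethylsilyloxy)phenyl]ethanone
Conditions: TBSCl (2.1 equiv), imidazole, DMF/CH2Cl2, 0 °C to rt
Reagents that add atoms: tert-butyldimethylsilyl chloride CC(C)(C)[Si](C)(C)Cl
Why: Phenol silylation takes the 4-OH and one ortho OH, while the last ortho OH stays locked in the hydrogen bond to the acetyl carbonyl, as in the standard selective bis-protection of phloroacetophenone.

Step 2
Reactants: 2 1-[2-hydroxy-4,6-bis(tert-butyldimethylsilyloxy)phenyl]ethanone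
Product: 3 1-[2-hydroxy-3-iodo-4,6-bis(tert-butyldimethylsilyloxy)phenyl]ethanone
Conditions: NIS (1.0 equiv), MeCN/CH2Cl2, 0 °C, dark
Reagents that add atoms: N-iodosuccinimide O=C1CCC(=O)N1I
Why: Electrophilic aromatic iodination should go ortho to the only free hydroxyl (C3), the regiochemistry known for the 4,6-dialkoxy analogues and reinforced here because C5 lies between two bulky silyloxy groups.

Step 3
Reactants: 3 1-[2-hydroxy-3-iodo-4,6-bis(tert-butyldimethylsilyloxy)phenyl]ethanone
Product: 4 1-[2-hydroxy-3-methyl-4,6-bis(tert-butyldimethylsilyloxy)phenyl]ethanone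
Conditions: MeZnCl (2.5 equiv), Pd(dppf)Cl2 (5 mol%), THF, 60 °C; aq NH4Cl
Reagents that add atoms: methylzinc chloride C[Zn]Cl
Why: Negishi cross-coupling of the aryl iodide with a methylzinc reagent, which deprotonates the phenol but attacks neither the ketone nor the silyl ethers, turns the iodide into the future C8 methyl.

Step 4
Reactants: 4 1-[2-hydroxy-3-methyl-4,6-bis(tert-butyldimethylsilyloxy)phenyl]ethanone; 5 3-methylbut-2-en-1-ol (prenol)
Product: 6 1-[3-methyl-2-(3-methylbut-2-enyloxy)-4,6-bis(tert-butyldimethylsilyloxy)phenyl]ethanone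
Conditions: PPh3, DIAD, THF, 0 °C to rt
Reagents that add atoms: none
Why: Mitsunobu etherification of the acidic chelated phenol with a primary allylic alcohol runs under neutral conditions that leave the base-labile aryl silyl ethers alone.

Step 5
Reactants: 6 1-[3-methyl-2-(3-methylbut-2-enyloxy)-4,6-bis(tert-butyldimethylsilyloxy)phenyl]ethanone
Product: 9 1-[2-hydroxy-3-methyl-5-(3-methylbut-2-enyl)-4,6-bis(tert-butyldimethylsilyloxy)phenyl]ethanone, via ortho-dienone 7 (not isolated), via para-dienone 8 (not isolated)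
Conditions: N,N-diethylaniline, 190 °C, Ar, sealed tube
Reagents that add atoms: none
Why: Aromatic Claisen rearrangement onto a blocked ortho carbon followed by Cope rearrangement (para-Claisen) can only end at C5, the one unsubstituted ring carbon, where tautomerisation restores the phenol and leaves a linear prenyl group para to the hydroxyl.

Step 6
Reactants: 10 2,4-dibromoanisole; 11 prenyl bromide (1-bromo-3-methylbut-2-ene)
Product: 13 4-bromo-1-methoxy-2-(3-methylbut-2-enyl)benzene, via (5-bromo-2-methoxyphenyl)lithium 12 (not isolated)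
Conditions: n-BuLi (1.05 equiv), Et2O, −78 °C; then CuBr·SMe2 (20 mol%), 11, −78 °C to rt
Reagents that add atoms: none
Why: Bromine–lithium exchange of 2,4-dibromoanisole is selective for the bromine ortho to the coordinating methoxy group, and copper-catalysed SN2 allylation of the aryllithium with prenyl bromide gives the linear prenyl arene.

Step 7
Reactants: 13 4-bromo-1-methoxy-2-(3-methylbut-2-enyl)benzene; 14 methyl acrylate
Product: 15 methyl (E)-3-[4-methoxy-3-(3-methylbut-2-enyl)phenyl]prop-2-enoate
Conditions: Pd(OAc)2 (3 mol%), P(o-tol)3 (6 mol%), Et3N, DMF, 100 °C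
Reagents that add atoms: none
Why: Mizoroki–Heck reaction of the aryl bromide with the acrylate gives the E-cinnamate, the trisubstituted prenyl alkene being inert to carbopalladation.

Step 8
Reactants: 15 methyl (E)-3-[4-methoxy-3-(3-methylbut-2-enyl)phenyl]prop-2-enoate
Product: 16 (E)-3-[4-methoxy-3-(3-methylbut-2-enyl)phenyl]prop-2-en-1-ol
Conditions: DIBAL-H (2.3 equiv), CH2Cl2, −78 °C; Rochelle salt
Reagents that add atoms: none
Why: DIBAL-H reduces the enoate in the 1,2 sense at low temperature to the E-allylic alcohol without touching either alkene.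

Step 9
Reactants: 16 (E)-3-[4-methoxy-3-(3-methylbut-2-enyl)phenyl]prop-2-en-1-ol
Product: 17 (E)-3-[4-methoxy-3-(3-methylbut-2-enyl)phenyl]prop-2-enyl methyl carbonate
Conditions: ClCO2Me, pyridine, CH2Cl2, 0 °C
Reagents that add atoms: methyl chloroformate COC(=O)Cl
Why: Acylation of the primary allylic alcohol with the chloroformate gives the allylic carbonate that serves as the ionisable leaving group in the next step.

Step 10
Reactants: 9 1-[2-hydroxy-3-methyl-5-(3-methylbut-2-enyl)-4,6-bis(tert-butyldimethylsilyloxy)phenyl]ethanone; 17 (E)-3-[4-methoxy-3-(3-methylbut-2-enyl)phenyl]prop-2-enyl methyl carbonate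
Product: 18 1-[2-{(1S)-1-[4-methoxy-3-(3-methylbut-2-enyl)phenyl]prop-2-enyloxy}-3-methyl-5-(3-methylbut-2-enyl)-4,6-bis(tert-butyldimethylsilyloxy)phenyl]ethanone
Conditions: [Ir(cod)Cl]2 (2 mol%), (Sa,Sc,Sc)-BINOL N,N-bis(1-phenylethyl)phosphoramidite (4 mol%), pre-activation with n-PrNH2 (50 °C, then evaporated); 9 (1.0 equiv), 17 (1.3 equiv), THF, rt to 35 °C
Reagents that add atoms: none
Why: In this iridium-catalysed asymmetric allylic etherification the cyclometalated Ir–phosphoramidite ionises the carbonate to an allyl complex, the phenoxide (formed by the released methoxide) attacks its aryl-substituted terminus to give the branched ether, and the (Sa,Sc,Sc) ligand is expected to direct attack to the face that gives the S configuration at the future C2.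

Step 11
Reactants: 18 1-[2-{(1S)-1-[4-methoxy-3-(3-methylbut-2-enyl)phenyl]prop-2-enyloxy}-3-methyl-5-(3-methylbut-2-enyl)-4,6-bis(tert-butyldimethylsilyloxy)phenyl]ethanone
Product: 19 1-(tert-butyldimethylsilyloxy)-1-[2-{(1S)-1-[4-methoxy-3-(3-methylbut-2-enyl)phenyl]prop-2-enyloxy}-3-methyl-5-(3-methylbut-2-enyl)-4,6-bis(tert-butyldimethylsilyloxy)phenyl]ethene
Conditions: TBSOTf (1.5 equiv), Et3N (3 equiv), CH2Cl2, −78 to 0 °C
Reagents that add atoms: tert-butyldimethylsilyl trifluoromethanesulfonate CC(C)(C)[Si](C)(C)OS(=O)(=O)C(F)(F)F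
Why: Soft enolisation of the methyl ketone with silyl triflate and amine can only give the terminal silyl enol ether, since there are no other α-hydrogens, and the excess amine keeps the medium non-acidic so that the ionisable allylic ether survives.

Step 12
Reactants: 19 1-(tert-butyldimethylsilyloxy)-1-[2-{(1S)-1-[4-methoxy-3-(3-methylbut-2-enyl)phenyl]prop-2-enyloxy}-3-methyl-5-(3-methylbut-2-enyl)-4,6-bis(tert-butyldimethylsilyloxy)phenyl]ethene
Product: 20 (2S)-4,5,7-tris(tert-butyldimethylsilyloxy)-2-[4-methoxy-3-(3-methylbut-2-enyl)phenyl]-8-methyl-6-(3-methylbut-2-enyl)-2H-chromene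
Conditions: Grubbs II (7.5 mol%), 1,4-benzoquinone (15 mol%), degassed PhMe (0.01 M), 70 °C, Ar sparge, dark
Reagents that add atoms: none
Why: The ruthenium benzylidene first exchanges onto the unhindered monosubstituted vinyl group of the allylic ether, and the resulting alkylidene adds intramolecularly across the 1,1-disubstituted silyl enol ether to a ruthenacyclobutane whose cycloreversion gives the C3=C4 bond and Ru=CH2, the two terminal CH2 groups leaving as ethylene. The closest known reaction is the ring-closing metathesis of silyl enol ethers with terminal alkenes to cyclic silyl enol ethers, together with the styrene/allyl ether metathesis that gives 2H-chromenes. Ring C closes as a six-membered ring by ring-closing metathesis between the alkene carbon on C2 and the enol carbon C4 on C4a, the two arms being held ortho on ring A. No stereocentre is formed; C2, set in step 10, takes no part in the bond changes, and benzoquinone, exclusion of light and the lowest workable temperature guard it against Ru–H isomerisation of the allylic ether and against reversible ring opening of the chromene. The step needs chemoselectivity for the two terminal alkenes over the two trisubstituted prenyl alkenes, which is secured because the carbene loads on the vinyl group, the prenyl groups react far more slowly and could only close meta- or para-bridged rings, and high dilution suppresses cross-metathesis.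

Step 13
Reactants: 20 (2S)-4,5,7-tris(tert-butyldimethylsilyloxy)-2-[4-methoxy-3-(3-methylbut-2-enyl)phenyl]-8-methyl-6-(3-methylbut-2-enyl)-2H-chromene
Product: 21 (2S)-5,7-dihydroxy-2-[4-methoxy-3-(3-methylbut-2-enyl)phenyl]-8-methyl-6-(3-methylbut-2-enyl)chroman-4-one
Conditions: TBAF (3.5 equiv), AcOH (3.5 equiv), THF, 0 °C
Reagents that add atoms: none
Why: Fluoride cleaves the silyl enol ether (protonation at C3 gives the C4 ketone) and both aryl silyl ethers, and the acetic acid buffer keeps phenoxide and enolate concentrations low so that retro-oxa-Michael opening and racemisation at C2 should be avoided.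

**Compound list**

1 | 2,4,6-trihydroxyacetophenone | CC(=O)c1c(O)cc(O)cc1O | starting material
2 | 1-[2-hydroxy-4,6-bis(tert-butyldimethylsilyloxy)phenyl]ethanone | CC(=O)c1c(O)cc(O[Si](C)(C)C(C)(C)C)cc1O[Si](C)(C)C(C)(C)C | intermediate
3 | 1-[2-hydroxy-3-iodo-4,6-bis(tert-butyldimethylsilyloxy)phenyl]ethanone | CC(=O)c1c(O)c(I)c(O[Si](C)(C)C(C)(C)C)cc1O[Si](C)(C)C(C)(C)C | intermediate
4 | 1-[2-hydroxy-3-methyl-4,6-bis(tert-butyldimethylsilyloxy)phenyl]ethanone | CC(=O)c1c(O)c(C)c(O[Si](C)(C)C(C)(C)C)cc1O[Si](C)(C)C(C)(C)C | intermediate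
5 | 3-methylbut-2-en-1-ol (prenol) | CC(C)=CCO | starting material
6 | 1-[3-methyl-2-(3-methylbut-2-enyloxy)-4,6-bis(tert-butyldimethylsilyloxy)phenyl]ethanone | CC(=O)c1c(OCC=C(C)C)c(C)c(O[Si](C)(C)C(C)(C)C)cc1O[Si](C)(C)C(C)(C)C | intermediate
7 | 2-acetyl-6-methyl-6-(2-methylbut-3-en-2-yl)-3,5-bis(tert-butyldimethylsilyloxy)cyclohexa-2,4-dien-1-one (ortho-dienone, racemic) | CC(=O)C1=C(O[Si](C)(C)C(C)(C)C)C=C(O[Si](C)(C)C(C)(C)C)C(C)(C(C)(C)C=C)C1=O | intermediate (not isolated)
8 | 2-acetyl-6-methyl-4-(3-methylbut-2-enyl)-3,5-bis(tert-butyldimethylsilyloxy)cyclohexa-2,5-dien-1-one (para-dienone) | CC(=O)C1=C(O[Si](C)(C)C(C)(C)C)C(CC=C(C)C)C(O[Si](C)(C)C(C)(C)C)=C(C)C1=O | intermediate (not isolated)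
9 | 1-[2-hydroxy-3-methyl-5-(3-methylbut-2-enyl)-4,6-bis(tert-butyldimethylsilyloxy)phenyl]ethanone | CC(=O)c1c(O)c(C)c(O[Si](C)(C)C(C)(C)C)c(CC=C(C)C)c1O[Si](C)(C)C(C)(C)C | intermediate
10 | 2,4-dibromoanisole | COc1ccc(Br)cc1Br | starting material
11 | prenyl bromide (1-bromo-3-methylbut-2-ene) | CC(C)=CCBr | starting material
12 | (5-bromo-2-methoxyphenyl)lithium | COc1ccc(Br)cc1[Li] | intermediate (not isolated)
13 | 4-bromo-1-methoxy-2-(3-methylbut-2-enyl)benzene | COc1ccc(Br)cc1CC=C(C)C | intermediate
14 | methyl acrylate | C=CC(=O)OC | starting material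
15 | methyl (E)-3-[4-methoxy-3-(3-methylbut-2-enyl)phenyl]prop-2-enoate | COC(=O)/C=C/c1ccc(OC)c(CC=C(C)C)c1 | intermediate
16 | (E)-3-[4-methoxy-3-(3-methylbut-2-enyl)phenyl]prop-2-en-1-ol | OC/C=C/c1ccc(OC)c(CC=C(C)C)c1 | intermediate
17 | (E)-3-[4-methoxy-3-(3-methylbut-2-enyl)phenyl]prop-2-enyl methyl carbonate | COC(=O)OC/C=C/c1ccc(OC)c(CC=C(C)C)c1 | intermediate
18 | 1-[2-{(1S)-1-[4-methoxy-3-(3-methylbut-2-enyl)phenyl]prop-2-enyloxy}-3-methyl-5-(3-methylbut-2-enyl)-4,6-bis(tert-butyldimethylsilyloxy)phenyl]ethanone | CC(=O)c1c(O[Si](C)(C)C(C)(C)C)c(CC=C(C)C)c(O[Si](C)(C)C(C)(C)C)c(C)c1O[C@@H](C=C)c1ccc(OC)c(CC=C(C)C)c1 | intermediate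
19 | 1-(tert-butyldimethylsilyloxy)-1-[2-{(1S)-1-[4-methoxy-3-(3-methylbut-2-enyl)phenyl]prop-2-enyloxy}-3-methyl-5-(3-methylbut-2-enyl)-4,6-bis(tert-butyldimethylsilyloxy)phenyl]ethene | C=C(O[Si](C)(C)C(C)(C)C)c1c(O[Si](C)(C)C(C)(C)C)c(CC=C(C)C)c(O[Si](C)(C)C(C)(C)C)c(C)c1O[C@@H](C=C)c1ccc(OC)c(CC=C(C)C)c1 | intermediate
20 | (2S)-4,5,7-tris(tert-butyldimethylsilyloxy)-2-[4-methoxy-3-(3-methylbut-2-enyl)phenyl]-8-methyl-6-(3-methylbut-2-enyl)-2H-chromene | COc1ccc([C@@H]2C=C(O[Si](C)(C)C(C)(C)C)c3c(O[Si](C)(C)C(C)(C)C)c(CC=C(C)C)c(O[Si](C)(C)C(C)(C)C)c(C)c3O2)cc1CC=C(C)C | intermediate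
21 | (2S)-5,7-dihydroxy-2-[4-methoxy-3-(3-methylbut-2-enyl)phenyl]-8-methyl-6-(3-methylbut-2-enyl)chroman-4-one | COc1ccc([C@@H]2CC(=O)c3c(O)c(CC=C(C)C)c(O)c(C)c3O2)cc1CC=C(C)C | target

**Step count**

Total: 13 steps. Longest linear sequence: 9 steps (steps 1–5 and 10–13); the carbonate arm is 4 steps (6–9) and joins at step 10.

**Steps most likely to fail**

Step 12 (key ring-closing metathesis). The carbene may stall as an unreactive alkoxy-carbene after engaging the electron-rich enol ether in the wrong sense, or turn over slowly at the crowded, twisted aryl enol ether. The allylic ether may isomerise through ruthenium hydrides, and enantiopurity at C2 may be lost on prolonged heating. Fallback, setting out from 9 and 13 and coming back at 21: ring C is closed at O1–C2 by the classical chalcone route. Bromine–lithium exchange of 13 and quenching with DMF gives 4-methoxy-3-(3-methylbut-2-enyl)benzaldehyde F1. The lithium dianion of 9 (LiHMDS, THF, −78 °C) adds to it to give the aldol adduct 3-hydroxy-1-[2-hydroxy-3-methyl-5-(3-methylbut-2-enyl)-4,6-bis(tert-butyldimethylsilyloxy)phenyl]-3-[4-methoxy-3-(3-methylbut-2-enyl)phenyl]propan-1-one F2, which is dehydrated (MsCl, Et3N) to the 2'-hydroxychalcone F3. Because only the future O1 hydroxyl is free, mild base (catalytic DBU or NaOAc) should close a single regioisomer by oxa-Michael addition, the racemic 5,7-bis(tert-butyldimethylsilyloxy)flavanone F4. Preparative chiral HPLC gives the (2S)-5,7-bis(tert-butyldimethylsilyloxy)flavanone F5, and buffered TBAF as in step 13 gives 21.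

Step 10 (iridium-catalysed etherification). The chelated, doubly ortho-substituted phenol may attack the allyl complex too slowly, so that linear ether or methyl ether forms instead. The electron-rich 1-arylallyl aryl ether may also re-ionise on the catalyst, eroding the branched selectivity and the enantiomeric purity. Fallback, setting out from 13 and 9 and coming back at 18: the stereocentre is set on the alcohol and the O1–C2 bond is made with inversion. Bromine–lithium exchange of 13 and addition to acrolein gives racemic 1-[4-methoxy-3-(3-methylbut-2-enyl)phenyl]prop-2-en-1-ol F6. MnO2 oxidation gives 1-[4-methoxy-3-(3-methylbut-2-enyl)phenyl]prop-2-en-1-one F7. Corey–Bakshi–Shibata reduction ((S)-Me-CBS, catecholborane, −78 °C) should give (1R)-1-[4-methoxy-3-(3-methylbut-2-enyl)phenyl]prop-2-en-1-ol F8. Mitsunobu coupling of this alcohol with 9 (PPh3, DIAD, toluene, −20 °C) gives 18 by SN2 inversion.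

Step 5 (para-Claisen–Cope). At 190 °C the prenyl ether may fragment back to phenol 4, a silyl group may migrate or be lost, or the sequence may stop before the Cope step delivers the prenyl group between the two silyloxy groups. Fallback, setting out from 4 and coming back at 9: bromination with NBS (MeCN, 0 °C) at the only free ring carbon gives 1-[5-bromo-2-hydroxy-3-methyl-4,6-bis(tert-butyldimethylsilyloxy)phenyl]ethanone F9. Stille coupling with tributyl(3-methylbut-2-enyl)stannane (Pd(PPh3)4, DMF, 90 °C) should then give 9 as the linear prenyl isomer.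

**Further compounds**

F1 | step 12 | 4-methoxy-3-(3-methylbut-2-enyl)benzaldehyde | COc1ccc(C=O)cc1CC=C(C)C
F2 | step 12 | 3-hydroxy-1-[2-hydroxy-3-methyl-5-(3-methylbut-2-enyl)-4,6-bis(tert-butyldimethylsilyloxy)phenyl]-3-[4-methoxy-3-(3-methylbut-2-enyl)phenyl]propan-1-one (racemic) | COc1ccc(C(O)CC(=O)c2c(O)c(C)c(O[Si](C)(C)C(C)(C)C)c(CC=C(C)C)c2O[Si](C)(C)C(C)(C)C)cc1CC=C(C)C
F3 | step 12 | (E)-1-[2-hydroxy-3-methyl-5-(3-methylbut-2-enyl)-4,6-bis(tert-butyldimethylsilyloxy)phenyl]-3-[4-methoxy-3-(3-methylbut-2-enyl)phenyl]prop-2-en-1-one | COc1ccc(/C=C/C(=O)c2c(O)c(C)c(O[Si](C)(C)C(C)(C)C)c(CC=C(C)C)c2O[Si](C)(C)C(C)(C)C)cc1CC=C(C)C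
F4 | step 12 | racemic 5,7-bis(tert-butyldimethylsilyloxy)-2-[4-methoxy-3-(3-methylbut-2-enyl)phenyl]-8-methyl-6-(3-methylbut-2-enyl)chroman-4-one | COc1ccc(C2CC(=O)c3c(O[Si](C)(C)C(C)(C)C)c(CC=C(C)C)c(O[Si](C)(C)C(C)(C)C)c(C)c3O2)cc1CC=C(C)C
F5 | step 12 | (2S)-5,7-bis(tert-butyldimethylsilyloxy)-2-[4-methoxy-3-(3-methylbut-2-enyl)phenyl]-8-methyl-6-(3-methylbut-2-enyl)chroman-4-one | COc1ccc([C@@H]2CC(=O)c3c(O[Si](C)(C)C(C)(C)C)c(CC=C(C)C)c(O[Si](C)(C)C(C)(C)C)c(C)c3O2)cc1CC=C(C)C
F6 | step 10 | racemic 1-[4-methoxy-3-(3-methylbut-2-enyl)phenyl]prop-2-en-1-ol | C=CC(O)c1ccc(OC)c(CC=C(C)C)c1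
F7 | step 10 | 1-[4-methoxy-3-(3-methylbut-2-enyl)phenyl]prop-2-en-1-one | C=CC(=O)c1ccc(OC)c(CC=C(C)C)c1
F8 | step 10 | (1R)-1-[4-methoxy-3-(3-methylbut-2-enyl)phenyl]prop-2-en-1-ol | O[C@H](C=C)c1ccc(OC)c(CC=C(C)C)c1
F9 | step 5 | 1-[5-bromo-2-hydroxy-3-methyl-4,6-bis(tert-butyldimethylsilyloxy)phenyl]ethanone | CC(=O)c1c(O)c(C)c(O[Si](C)(C)C(C)(C)C)c(Br)c1O[Si](C)(C)C(C)(C)C
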